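**Plan**

Numbering: benzofuran numbering O1, C2, C3, C3a, C4–C7, C7a. C9 is the CH2OH carbon on C3. Ring A is the guaiacyl ring on C2, ring B the benzo ring, ring C the dihydrofuran.
Retrosynthesis: remove the sulfate ester, trace C9–OH back to C9–SiMe2Ph, then cut ring C at O1–C7a and C2–C3 in one stroke to give O-benzylvanillin and a ring B benzyl anion with a leaving group on C7a. Ring B is then cut at C3a–C3, C7a–S and C5–chain.
Enabling feature: C3 is benzylic to ring B and hangs on C3a, next to C7a, while O1–C2 is the aldehyde carbon of ring A. A group on C7a that steers metalation of C3 and can also leave turns C3–C3a–C7a into a three-atom partner for C=O, and the alkoxide O1 is formed five atoms from C7a.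
Forward: two B-alkyl Suzuki couplings and one lithiation/sulfinylation dress 3-bromo-5-iodoanisole (ring B). Step 4 joins ring A and closes ring C. Desilylation, sulfation, Fleming–Tamao oxidation and hydrogenolysis follow.
Stereochemistry: the only chiral source is the sulfur of menthyl p-toluenesulfinate. It sets C3 through a chelated benzyllithium, C3 and the lithium bridge set C2 (trans), and the sulfinyl group leaves in the same step.
Silicon on C9 prevents β-elimination in the carbanion and keeps C9–OH masked during sulfation, so the two primary alcohols never need to be differentiated.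

Key step: step 4

Assumption: the target is drawn as the free hydrogen sulfate; the ester is carried as its sodium salt and protonated only in the last operation, because alkyl hydrogen sulfates hydrolyse under their own acidity.
Assumption: the sense of induction in step 4 is derived from the chelate model given there; should it prove opposite, the enantiomeric menthyl sulfinate (also commercial) would be used in step 2 with no other change.

**Step 1**
Reactants: 1 allyloxy(tert-butyl)dimethylsilane; 2 1-bromo-3-iodo-5-methoxybenzene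
Product: 4 1-bromo-3-[3-(tert-butyldimethylsilyloxy)propyl]-5-methoxybenzene, via B-alkyl-9-BBN 3 (not isolated)
Conditions: 1, 9-BBN, THF, 0 °C to rt; then 2, PdCl2(dppf) (3 mol %), aq K3PO4, THF/DMF, rt
Reagents that add atoms: none
Why: Anti-Markovnikov hydroboration and B-alkyl Suzuki–Miyaura coupling, in which zerovalent palladium inserts into the C–I bond of 2 far faster than into its C–Br bond at room temperature, so that the bromine is kept for steps 2 and 3.

**Step 2**
Reactants: 4 1-bromo-3-[3-(tert-butyldimethylsilyloxy)propyl]-5-methoxybenzene; 5 (1R,2S,5R)-menthyl (S)-p-toluenesulfinate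
Product: 7 (S)-1-bromo-5-[3-(tert-butyldimethylsilyloxy)propyl]-3-methoxy-2-(p-tolylsulfinyl)benzene, via aryllithium 6 (not isolated)
Conditions: LDA (1.05 equiv), THF, −78 °C; cannulated into 5 (1.2 equiv), THF, −78 °C; aq NH4Cl
Reagents that add atoms: none
Why: Directed ortho-lithiation takes the only ring hydrogen flanked by Br and OMe (the future C7a), and the Andersen sulfoxide synthesis then replaces menthoxide at sulfur with inversion, which fixes the (S)-sulfur stereocentre; −78 °C and inverse addition hold back aryne formation and sulfoxide ligand exchange.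

**Step 3**
Reactants: 7 (S)-1-bromo-5-[3-(tert-butyldimethylsilyloxy)propyl]-3-methoxy-2-(p-tolylsulfinyl)benzene; 8 dimethyl(phenyl)(vinyl)silane
Product: 10 (S)-5-[3-(tert-butyldimethylsilyloxy)propyl]-1-{2-[dimethyl(phenyl)silyl]ethyl}-3-methoxy-2-(p-tolylsulfinyl)benzene, via B-silylethyl-9-BBN 9 (not isolated)
Conditions: 8, 9-BBN, THF, rt; then water, 7, Pd(OAc)2 (5 mol %), SPhos (10 mol %), K3PO4, THF, 60 °C
Reagents that add atoms: none
Why: B-alkyl Suzuki–Miyaura coupling of the terminal 9-BBN adduct of the vinylsilane, in which a bulky electron-rich phosphine copes with the ortho-sulfinyl bromide and the sulfur stereocentre is configurationally stable at this temperature.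

**Step 4**
Reactants: 10 (S)-5-[3-(tert-butyldimethylsilyloxy)propyl]-1-{2-[dimethyl(phenyl)silyl]ethyl}-3-methoxy-2-(p-tolylsulfinyl)benzene; 11 4-benzyloxy-3-methoxybenzaldehyde
Product: 14 (2S,3S)-2-(4-benzyloxy-3-methoxyphenyl)-5-[3-(tert-butyldimethylsilyloxy)propyl]-3-{[dimethyl(phenyl)silyl]methyl}-7-methoxy-2,3-dihydrobenzofuran (trans), via benzyllithium 12 (not isolated), via lithium alkoxide 13 (not isolated)
Conditions: LDA (1.2 equiv), THF, −78 °C; 11 (1.3 equiv), −78 °C; then KOtBu (1.5 equiv), −78 to 45 °C; water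
Reagents that add atoms: none
Why: Proposed new method: LDA removes one C3–H of 10 under complex-induced proximity to the sulfinyl oxygen, the chelated benzyllithium 12 adds to the carbonyl carbon of 11 (C2–C3 bond), and the alkoxide 13, whose O1 is thereby placed five atoms from C7a, expels p-toluenesulfenate from C7a once potassium has replaced lithium (O1–C7a bond), either by addition–elimination or by ligand coupling within an O–S sulfurane. The closest known reaction types are the one-pot addition/ipso-substitution of ortho-sulfinyl benzyl carbanions to imines, which gives indolines, and the KOtBu-mediated etherification of aryl sulfoxides by alcohols; new here are the oxygen nucleophile in the tandem mode and the electron-rich ring B. Ring C closes in the 5-exo-trig mode (O1 attacks C7a of the C7a=C7 bond and the C7a–S bond breaks outside the new ring) with the C2–O1 bond untouched, so that C2 keeps the configuration gained in the addition. C3 is controlled by the sulfur stereocentre: in the six-membered C3–Li···O–S chelate the p-tolyl group stands on one face of ring B (the C7 methoxy group forbids the other rotamer), the CH2Si arm points away from sulfur toward C4–H, and the aldehyde is delivered by lithium on the face anti to p-tolyl. C2 is controlled by C3 and the lithium bridge: with the carbonyl oxygen held on the sulfinyl side and ring A placed anti to ring B, the staggered transition state gives the (1S,2S) adduct, which is the one that closes to the trans ring. The step needs metalation at C3 only (secured by the ortho sulfinyl group against the C5 benzylic CH2 and the tolyl CH3), a carbanion that cannot eliminate (secured by silicon in place of oxygen on C9) and a single oxygen able to reach C7a (secured by the silyl ether on the chain and the benzyl ether on ring A).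

**Step 5**
Reactants: 14 (2S,3S)-2-(4-benzyloxy-3-methoxyphenyl)-5-[3-(tert-butyldimethylsilyloxy)propyl]-3-{[dimethyl(phenyl)silyl]methyl}-7-methoxy-2,3-dihydrobenzofuran
Product: 15 3-[(2S,3S)-2-(4-benzyloxy-3-methoxyphenyl)-3-{[dimethyl(phenyl)silyl]methyl}-7-methoxy-2,3-dihydrobenzofuran-5-yl]propan-1-ol
Conditions: TBAF (1.2 equiv), THF, rt
Reagents that add atoms: none
Why: Fluoride-mediated silyl ether cleavage driven by the Si–F bond, while the carbon-bound SiMe2Ph group, which has no neighbouring hydroxyl, is inert to TBAF at room temperature.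

**Step 6**
Reactants: 15 3-[(2S,3S)-2-(4-benzyloxy-3-methoxyphenyl)-3-{[dimethyl(phenyl)silyl]methyl}-7-methoxy-2,3-dihydrobenzofuran-5-yl]propan-1-ol
Product: 16 sodium 3-[(2S,3S)-2-(4-benzyloxy-3-methoxyphenyl)-3-{[dimethyl(phenyl)silyl]methyl}-7-methoxy-2,3-dihydrobenzofuran-5-yl]propyl sulfate
Conditions: SO3·pyridine (3 equiv), pyridine, rt; aq NaHCO3
Reagents that add atoms: sulfur trioxide pyridine complex, O=S(=O)([O-])[n+]1ccccc1; sodium hydrogen carbonate, [Na+].OC([O-])=O
Why: O-sulfation of the only free hydroxyl with the SO3–pyridine complex, with no regiochemical question because C9 still carries silicon and the phenol its benzyl group.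

**Step 7**
Reactants: 16 sodium 3-[(2S,3S)-2-(4-benzyloxy-3-methoxyphenyl)-3-{[dimethyl(phenyl)silyl]methyl}-7-methoxy-2,3-dihydrobenzofuran-5-yl]propyl sulfate
Product: 17 sodium 3-[(2S,3R)-2-(4-benzyloxy-3-methoxyphenyl)-3-(hydroxymethyl)-7-methoxy-2,3-dihydrobenzofuran-5-yl]propyl sulfate
Conditions: KH, t-BuOOH (decane), NMP, 0 °C to rt; then 16, TBAF, 70 °C; aq Na2S2O3, NaCl wash (sodium form)
Reagents that add atoms: tert-butyl hydroperoxide, CC(C)(C)OO
Why: Fleming–Tamao oxidation in its nucleophilic (basic) variant, in which peroxide and fluoride attack silicon, phenyl is expelled and the C9–Si bond migrates to oxygen; the monoalkyl sulfate anion (inert to base and nucleophiles), the benzyl ether, the electron-rich rings and the acid-sensitive C2–O1 bond are untouched and no stereocentre takes part.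

**Step 8**
Reactants: 17 sodium 3-[(2S,3R)-2-(4-benzyloxy-3-methoxyphenyl)-3-(hydroxymethyl)-7-methoxy-2,3-dihydrobenzofuran-5-yl]propyl sulfate
Product: 19 3-[(2S,3R)-2-(4-hydroxy-3-methoxyphenyl)-3-(hydroxymethyl)-7-methoxy-2,3-dihydrobenzofuran-5-yl]propyl hydrogen sulfate (CNP0220090.1), via sodium salt 18 (not isolated)
Conditions: H2 (1 atm), Pd/C (10 %), MeOH, rt; filtration; aq HCl (1.0 equiv), 0 °C, C18 desalting, freeze-drying
Reagents that add atoms: none
Why: Hydrogenolysis of the aryl benzyl ether, under which the cyclic C2–O1 bond of 2-aryl-2,3-dihydrobenzofurans and the sulfate anion persist, followed by protonation with one equivalent of acid in the cold so that neither the ester nor C2 is disturbed.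

**Compound list**

1 | allyloxy(tert-butyl)dimethylsilane | C=CCO[Si](C)(C)C(C)(C)C | starting material
2 | 1-bromo-3-iodo-5-methoxybenzene | COc1cc(Br)cc(I)c1 | starting material
3 | 9-[3-(tert-butyldimethylsilyloxy)propyl]-9-borabicyclo[3.3.1]nonane | CC(C)(C)[Si](C)(C)OCCCB1C2CCCC1CCC2 | intermediate
4 | 1-bromo-3-[3-(tert-butyldimethylsilyloxy)propyl]-5-methoxybenzene | COc1cc(Br)cc(CCCO[Si](C)(C)C(C)(C)C)c1 | intermediate
5 | (1R,2S,5R)-menthyl (S)-p-toluenesulfinate | C[C@@H]1CC[C@H]([C@@H](C1)O[S@](=O)c2ccc(C)cc2)C(C)C | starting material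
6 | 2-bromo-4-[3-(tert-butyldimethylsilyloxy)propyl]-6-methoxyphenyllithium | COc1cc(CCCO[Si](C)(C)C(C)(C)C)cc(Br)c1[Li] | intermediate
7 | (S)-1-bromo-5-[3-(tert-butyldimethylsilyloxy)propyl]-3-methoxy-2-(p-tolylsulfinyl)benzene | COc1cc(CCCO[Si](C)(C)C(C)(C)C)cc(Br)c1[S@@](=O)c1ccc(C)cc1 | intermediate
8 | dimethyl(phenyl)(vinyl)silane | C=C[Si](C)(C)c1ccccc1 | starting material
9 | 9-{2-[dimethyl(phenyl)silyl]ethyl}-9-borabicyclo[3.3.1]nonane | C[Si](C)(CCB1C2CCCC1CCC2)c1ccccc1 | intermediate
10 | (S)-5-[3-(tert-butyldimethylsilyloxy)propyl]-1-{2-[dimethyl(phenyl)silyl]ethyl}-3-methoxy-2-(p-tolylsulfinyl)benzene | COc1cc(CCCO[Si](C)(C)C(C)(C)C)cc(CC[Si](C)(C)c2ccccc2)c1[S@@](=O)c1ccc(C)cc1 | intermediate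
11 | 4-benzyloxy-3-methoxybenzaldehyde | COc1cc(C=O)ccc1OCc1ccccc1 | starting material
12 | sulfinyl-chelated benzyllithium from 10 (lithium on the face later taken by C2) | [Li][C@@H](C[Si](C)(C)c1ccccc1)c1cc(CCCO[Si](C)(C)C(C)(C)C)cc(OC)c1[S@@](=O)c1ccc(C)cc1 | intermediate
13 | lithium (1S,2S)-1-(4-benzyloxy-3-methoxyphenyl)-2-{5-[3-(tert-butyldimethylsilyloxy)propyl]-3-methoxy-2-[(S)-p-tolylsulfinyl]phenyl}-3-[dimethyl(phenyl)silyl]propan-1-olate | [Li+].COc1cc([C@@H]([O-])[C@@H](C[Si](C)(C)c2ccccc2)c2cc(CCCO[Si](C)(C)C(C)(C)C)cc(OC)c2[S@@](=O)c2ccc(C)cc2)ccc1OCc1ccccc1 | intermediate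
14 | (2S,3S)-2-(4-benzyloxy-3-methoxyphenyl)-5-[3-(tert-butyldimethylsilyloxy)propyl]-3-{[dimethyl(phenyl)silyl]methyl}-7-methoxy-2,3-dihydrobenzofuran | COc1cc([C@H]2Oc3c(OC)cc(CCCO[Si](C)(C)C(C)(C)C)cc3[C@@H]2C[Si](C)(C)c2ccccc2)ccc1OCc1ccccc1 | intermediate
15 | 3-[(2S,3S)-2-(4-benzyloxy-3-methoxyphenyl)-3-{[dimethyl(phenyl)silyl]methyl}-7-methoxy-2,3-dihydrobenzofuran-5-yl]propan-1-ol | COc1cc([C@H]2Oc3c(OC)cc(CCCO)cc3[C@@H]2C[Si](C)(C)c2ccccc2)ccc1OCc1ccccc1 | intermediate
16 | sodium 3-[(2S,3S)-2-(4-benzyloxy-3-methoxyphenyl)-3-{[dimethyl(phenyl)silyl]methyl}-7-methoxy-2,3-dihydrobenzofuran-5-yl]propyl sulfate | [Na+].COc1cc([C@H]2Oc3c(OC)cc(CCCOS(=O)(=O)[O-])cc3[C@@H]2C[Si](C)(C)c2ccccc2)ccc1OCc1ccccc1 | intermediate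
17 | sodium 3-[(2S,3R)-2-(4-benzyloxy-3-methoxyphenyl)-3-(hydroxymethyl)-7-methoxy-2,3-dihydrobenzofuran-5-yl]propyl sulfate | [Na+].COc1cc([C@H]2Oc3c(OC)cc(CCCOS(=O)(=O)[O-])cc3[C@@H]2CO)ccc1OCc1ccccc1 | intermediate
18 | sodium 3-[(2S,3R)-2-(4-hydroxy-3-methoxyphenyl)-3-(hydroxymethyl)-7-methoxy-2,3-dihydrobenzofuran-5-yl]propyl sulfate | [Na+].COc1cc([C@H]2Oc3c(OC)cc(CCCOS(=O)(=O)[O-])cc3[C@@H]2CO)ccc1O | intermediate
19 | 3-[(2S,3R)-2-(4-hydroxy-3-methoxyphenyl)-3-(hydroxymethyl)-7-methoxy-2,3-dihydrobenzofuran-5-yl]propyl hydrogen sulfate | COc1cc([C@H]2Oc3c(OC)cc(CCCOS(=O)(=O)O)cc3[C@@H]2CO)ccc1O | target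

Total step count: 8. Longest linear sequence: 8 steps (1 or 2 to 19). Compounds 5, 8 and 11 are bought.

**Steps most likely to fail**

Step 4. The ipso substitution may be too slow on the electron-rich ring B, so that the alkoxide persists or reverts to its components. The alkoxide may instead attack the silicon on C9 with loss of phenyl. The facial selectivity at the aldehyde may also be modest. The fallback uses known chemistry and makes the two bonds one after the other. It sets out from 10 and 11 and comes back at 14. The addition is quenched at −78 °C with aq NH4Cl to give the carbinol (1S,2S)-1-(4-benzyloxy-3-methoxyphenyl)-2-{5-[3-(tert-butyldimethylsilyloxy)propyl]-3-methoxy-2-[(S)-p-tolylsulfinyl]phenyl}-3-[dimethyl(phenyl)silyl]propan-1-ol F1, from which any C2 epimer is removed by chromatography. Sulfoxide–lithium exchange (t-BuLi, THF, −78 °C) with an iodine quench gives the aryl iodide F2. An intramolecular Ullmann etherification (CuI, 1,10-phenanthroline, Cs2CO3, toluene, 110 °C) then closes ring C with retention at C2 and gives 14.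

Step 7. Oxidation on the amphiphilic sulfate salt may suffer from incomplete phenyl displacement at silicon, from cation scrambling that hampers isolation, or from slow loss of the sulfate at 70 °C. The fallback oxidises before sulfation and differentiates the two alcohols by protecting groups. It sets out from 15 and comes back at 18.
- The same basic Fleming–Tamao conditions applied to 15 give the diol F3.
- Trityl chloride (pyridine, DMAP, 0 °C) takes the unhindered chain hydroxyl to give the trityl ether F4.
- NaH/BnBr (THF/DMF) gives the C9 benzyl ether F5.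
- TsOH (cat.) in MeOH/CH2Cl2 removes the trityl group to give the alcohol F6.
- SO3·pyridine followed by NaHCO3 gives the sodium sulfate F7.
- Hydrogenolysis (H2, Pd/C, MeOH) removes both benzyl groups and gives 18, which is protonated as in step 8.

Step 2. Aryllithium 6 may lose LiBr to an aryne. Its attack at sulfur may be sluggish because both ortho positions are occupied. Ligand exchange between 6 and product 7 may erode the optical purity. The fallback changes the organometal through an isolated halide. It sets out from 4 and comes back at 7. Lithiation as in step 2 with an iodine quench gives 1-bromo-5-[3-(tert-butyldimethylsilyloxy)propyl]-2-iodo-3-methoxybenzene F8. Selective iodine–magnesium exchange (iPrMgCl·LiCl, THF, −40 °C) gives the arylmagnesium chloride F9, which is more stable toward aryne formation. F9 reacts with 5 between −20 and 0 °C in the classical Grignard form of the Andersen synthesis to give 7.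

**Further compounds**

F1 | step 4 | (1S,2S)-1-(4-benzyloxy-3-methoxyphenyl)-2-{5-[3-(tert-butyldimethylsilyloxy)propyl]-3-methoxy-2-[(S)-p-tolylsulfinyl]phenyl}-3-[dimethyl(phenyl)silyl]propan-1-ol | COc1cc([C@@H](O)[C@@H](C[Si](C)(C)c2ccccc2)c2cc(CCCO[Si](C)(C)C(C)(C)C)cc(OC)c2[S@@](=O)c2ccc(C)cc2)ccc1OCc1ccccc1
F2 | step 4 | (1S,2S)-1-(4-benzyloxy-3-methoxyphenyl)-2-{5-[3-(tert-butyldimethylsilyloxy)propyl]-2-iodo-3-methoxyphenyl}-3-[dimethyl(phenyl)silyl]propan-1-ol | COc1cc([C@@H](O)[C@@H](C[Si](C)(C)c2ccccc2)c2cc(CCCO[Si](C)(C)C(C)(C)C)cc(OC)c2I)ccc1OCc1ccccc1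
F3 | step 7 | 3-[(2S,3R)-2-(4-benzyloxy-3-methoxyphenyl)-3-(hydroxymethyl)-7-methoxy-2,3-dihydrobenzofuran-5-yl]propan-1-ol | COc1cc([C@H]2Oc3c(OC)cc(CCCO)cc3[C@@H]2CO)ccc1OCc1ccccc1
F4 | step 7 | [(2S,3R)-2-(4-benzyloxy-3-methoxyphenyl)-7-methoxy-5-(3-trityloxypropyl)-2,3-dihydrobenzofuran-3-yl]methanol | COc1cc([C@H]2Oc3c(OC)cc(CCCOC(c4ccccc4)(c4ccccc4)c4ccccc4)cc3[C@@H]2CO)ccc1OCc1ccccc1
F5 | step 7 | (2S,3R)-2-(4-benzyloxy-3-methoxyphenyl)-3-(benzyloxymethyl)-7-methoxy-5-(3-trityloxypropyl)-2,3-dihydrobenzofuran | COc1cc([C@H]2Oc3c(OC)cc(CCCOC(c4ccccc4)(c4ccccc4)c4ccccc4)cc3[C@@H]2COCc2ccccc2)ccc1OCc1ccccc1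
F6 | step 7 | 3-[(2S,3R)-2-(4-benzyloxy-3-methoxyphenyl)-3-(benzyloxymethyl)-7-methoxy-2,3-dihydrobenzofuran-5-yl]propan-1-ol | COc1cc([C@H]2Oc3c(OC)cc(CCCO)cc3[C@@H]2COCc2ccccc2)ccc1OCc1ccccc1
F7 | step 7 | sodium 3-[(2S,3R)-2-(4-benzyloxy-3-methoxyphenyl)-3-(benzyloxymethyl)-7-methoxy-2,3-dihydrobenzofuran-5-yl]propyl sulfate | [Na+].COc1cc([C@H]2Oc3c(OC)cc(CCCOS(=O)(=O)[O-])cc3[C@@H]2COCc2ccccc2)ccc1OCc1ccccc1
F8 | step 2 | 1-bromo-5-[3-(tert-butyldimethylsilyloxy)propyl]-2-iodo-3-methoxybenzene | COc1cc(CCCO[Si](C)(C)C(C)(C)C)cc(Br)c1I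
F9 | step 2 | 2-bromo-4-[3-(tert-butyldimethylsilyloxy)propyl]-6-methoxyphenylmagnesium chloride | COc1cc(CCCO[Si](C)(C)C(C)(C)C)cc(Br)c1[Mg]Cl
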